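## Retrosynthetic overview

1. Enabling feature: the 3(2H)-furanone ring O–C10–C1(=O)–C2H=C3 is the cyclo-isomer of an α′-hydroxy ynone. C10 carries both the ring oxygen and the acyl carbon C1, and C1–C2 is also a bond of the ten-membered carbocycle C1–C10, so C1–C2 and O–C3 are disconnected together.
2. This gives a seco compound: a cis-disubstituted α-methylene-γ-butyrolactone with an S-ethyl α-hydroxy thioester (O, C10, C1) on the C7 arm and a terminal enyne (C2≡C3–C4=C15) on the C6 arm. One Pd/Cu cascade closes the carbocycle (C1–C2) and the furanone (O–C3).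
3. The seco compound comes from an indium Barbier union (C7–C8 bond; C7 and C8 set under control of C6) of a (Z)-2-(bromomethyl)enoate and a thioester aldehyde, then O8 acylation and acid-induced acetonide loss with lactonisation.
4. Bromide: C5/C6 are bought as 2,3-O-isopropylidene-D-erythronolactone (acetylide addition, Wittig, oxidation, Morita–Baylis–Hillman, SN2′ bromination). Aldehyde: C10 comes from the (S)-lactic acid dioxolanone (enolate allylation, thiolysis, ozonolysis).
5. Ring order: butyrolactone (step 11), then ten-membered carbocycle and furanone together (step 12); no protecting-group step follows.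

Key step: step 12

Remark: locants C1–C15 follow germacrane numbering (C1 ketone carbon, C2/C3 furanone alkene carbons, C4=C15 exocyclic alkene, C5 carbinol, C6/C7 lactone ring fusion, C8 ester carbinol, C10 quaternary carbon, C11–C13 methylene lactone). Metalated forms of numbered compounds (lithium acetylide of 2, lithium enolate of 10, allylindium species from 9) are treated as activated forms of those compounds and are not numbered.
Remark: (2S,5S)-2-tert-butyl-5-methyl-1,3-dioxolan-4-one is taken as a catalogue compound; otherwise it is one step from (S)-lactic acid and pivalaldehyde.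

## Route

Step 1
Reactants: 1 2,3-O-isopropylidene-D-erythronolactone; 2 ethynyl(trimethyl)silane
Product: 3 (3aR,6aR)-2,2-dimethyl-4-[(trimethylsilyl)ethynyl]tetrahydrofuro[3,4-d][1,3]dioxol-4-ol (mixture of anomers)
Conditions: 2, n-BuLi, THF, −78 °C; then 1, −78 °C; aq NH4Cl
Reagents that add atoms: none
Why: 1,2-addition of a lithium acetylide to a γ-lactone stops at the lithium lactolate at −78 °C, so one alkynyl group enters; the two stereocentres are locked in the cis-fused bicycle and cannot epimerise.

Step 2
Reactants: 3 alkynyl hemiketal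
Product: 5 [(4R,5S)-5-(but-1-en-3-yn-2-yl)-2,2-dimethyl-1,3-dioxolan-4-yl]methanol, via silylated enyne alcohol 4 (not isolated)
Conditions: Ph3PCH3Br, KOtBu, THF, 0 °C to rt; then MeOH, K2CO3, rt
Reagents that add atoms: methyltriphenylphosphonium bromide, C[P+](c1ccccc1)(c1ccccc1)c1ccccc1.[Br-]
Why: Wittig methylenation should act on the ring-opened hydroxy ynone tautomer of the hemiketal, with the silyl cap hindering conjugate addition, and base-mediated methanolysis then cleaves the C(sp)–Si bond; no stereocentre is formed.

Step 3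
Reactants: 5 enyne alcohol
Product: 6 (4S,5S)-5-(but-1-en-3-yn-2-yl)-2,2-dimethyl-1,3-dioxolane-4-carbaldehyde
Conditions: Dess–Martin periodinane, NaHCO3, CH2Cl2, 0 °C to rt
Reagents that add atoms: none
Why: Dess–Martin oxidation under buffered, non-basic conditions should give the aldehyde without epimerising the α-alkoxy centre of the cis-dioxolane; the aldehyde is used without chromatography.

Step 4
Reactants: 6 aldehyde; 7 methyl prop-2-enoate
Product: 8 methyl 2-{[(4R,5S)-5-(but-1-en-3-yn-2-yl)-2,2-dimethyl-1,3-dioxolan-4-yl](hydroxy)methyl}prop-2-enoate (carbinol epimers)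
Conditions: 7 (excess), DABCO, 1,4-dioxane/H2O (1:1), rt
Reagents that add atoms: none
Why: Morita–Baylis–Hillman reaction of an activated α-alkoxy aldehyde, accelerated in aqueous dioxane; the new carbinol centre forms as a mixture, which does not matter because it becomes sp2 in step 5.

Step 5
Reactants: 8 allylic alcohol
Product: 9 methyl (2Z)-2-(bromomethyl)-3-[(4R,5S)-5-(but-1-en-3-yn-2-yl)-2,2-dimethyl-1,3-dioxolan-4-yl]prop-2-enoate
Conditions: NBS, Me2S, CH2Cl2, 0 °C; then 8, 0 °C to rt
Reagents that add atoms: N-bromosuccinimide, O=C1CCC(=O)N1Br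
Why: Corey–Kim-type activation of the alcohol as an alkoxysulfonium salt and SN2′ attack of bromide should give the rearranged primary allylic bromide, the trisubstituted alkene forming with the ester trans to the dioxolanyl group (Z) for steric reasons.

Step 6
Reactants: 10 (2S,5S)-2-tert-butyl-5-methyl-1,3-dioxolan-4-one; 11 3-bromoprop-1-ene
Product: 12 (2S,5R)-2-tert-butyl-5-methyl-5-(prop-2-en-1-yl)-1,3-dioxolan-4-one
Conditions: LiN(i-Pr)2, THF, −78 °C; then 11, −78 to −30 °C
Reagents that add atoms: none
Why: alkylation of the dioxolanone lithium enolate (self-regeneration of stereocentres): the tert-butyl group on the acetal carbon shields one face, so the allyl group enters trans to it and sets the quaternary centre that becomes C10 (R).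

Step 7
Reactants: 12 allyl dioxolanone
Product: 13 S-ethyl (2R)-2-hydroxy-2-methylpent-4-enethioate
Conditions: AlMe3, EtSH, CH2Cl2, 0 °C; then 12, 0 °C to rt; aq potassium sodium tartrate (KNaC4H4O6)
Reagents that add atoms: ethanethiol, CCS
Why: thiolysis of the acylal-type ester by a dimethylaluminium thiolate: acyl–oxygen cleavage releases a hemiacetal alkoxide that collapses to pivalaldehyde, leaving the tertiary α-hydroxy thioester with the quaternary centre untouched.

Step 8
Reactants: 13 thioester alkene
Product: 14 S-ethyl (2R)-2-hydroxy-2-methyl-4-oxobutanethioate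
Conditions: O3, CH2Cl2, −78 °C; then PPh3, −78 °C to rt
Reagents that add atoms: ozone, [O-][O+]=O
Why: ozonolysis of the isolated terminal alkene with reductive work-up; thioester and tertiary alcohol should be inert at −78 °C and no stereocentre is affected.

Step 9
Reactants: 9 allylic bromide; 14 aldehyde
Product: 15 methyl (3R,4R,6R)-3-[(4R,5S)-5-(but-1-en-3-yn-2-yl)-2,2-dimethyl-1,3-dioxolan-4-yl]-7-(ethylsulfanyl)-4,6-dihydroxy-6-methyl-2-methylidene-7-oxoheptanoate
Conditions: In powder, THF/H2O (1:1), rt
Reagents that add atoms: none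
Why: indium-mediated Barbier allylation: the (Z)-2-(alkoxycarbonyl)allylindium species reacts at its γ-carbon through a closed six-membered (Zimmerman–Traxler-type) transition state, which should turn the Z geometry into the syn relationship of C7 and C8, while the C6 stereocentre selects the face of the allyl unit (H6 eclipses the alkene by allylic 1,3-strain, and the aldehyde is delivered on the side of the dioxolane oxygen O6, to which indium can coordinate, away from the cis enyne substituent on C5), so that (7R,8R) is expected.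

Step 10
Reactants: 15 diol
Product: 16 methyl (3R,4R,6R)-3-[(4R,5S)-5-(but-1-en-3-yn-2-yl)-2,2-dimethyl-1,3-dioxolan-4-yl]-7-(ethylsulfanyl)-6-hydroxy-6-methyl-2-methylidene-4-[(2-methylpropanoyl)oxy]-7-oxoheptanoate
Conditions: i-PrCOCl, pyridine, DMAP (cat.), CH2Cl2, 0 °C
Reagents that add atoms: 2-methylpropanoyl chloride, CC(C)C(Cl)=O
Why: DMAP-catalysed acylation should take the secondary C8 hydroxyl and leave the hindered tertiary C10 hydroxyl, and it removes the only hydroxyl that could attack the thioester or the methyl ester through a five-membered ring.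

Step 11
Reactants: 16 acetonide ester
Product: 18 S-ethyl (2R,4R)-2-hydroxy-4-{(2R,3R)-2-[(1S)-1-hydroxy-2-methylidenebut-3-yn-1-yl]-4-methylidene-5-oxooxolan-3-yl}-2-methyl-4-[(2-methylpropanoyl)oxy]butanethioate, via diol 17 (not isolated)
Conditions: CF3CO2H/H2O (9:1), 0 °C to rt; then toluene, evaporation
Reagents that add atoms: none
Why: acid-catalysed acetal hydrolysis followed by lactonisation: of the two freed hydroxyls the one on C6 should close the five-membered α-methylene-γ-butyrolactone on the methyl ester (5-exo-trig, favoured over the six-membered lactone through O5), with the cis arrangement of the two arms already fixed in step 9; thioester, isobutyrate and tertiary alcohol tolerate aqueous CF3CO2H.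

Step 12
Reactants: 18 seco thioester
Product: 20 (5S,6R,7R,8R,10R)-5-hydroxy-8-(2-methylpropanoyloxy)-1-oxo-3,10-epoxygermacra-2,4(15),11(13)-trien-12,6-olide (CNP0384113.1), via cyclodecenynone 19 (not isolated)
Conditions: PdCl2(dppf) (10 mol%), tri(2-furyl)phosphine (25 mol%), CuI (1.7 equiv), Et3N, DMF, 50 °C, slow addition of 18 (final 2 mM), argon
Reagents that add atoms: none
Why: Proposed new method: zerovalent palladium inserts into the C1–S bond of the α-hydroxy thioester, the copper acetylide of C2 transmetalates to the acyl divalent palladium so that the chain is first closed as a flexible eleven-membered acyl(alkynyl)palladacycle, and reductive elimination forms C1–C2 and thereby the ten-membered carbocycle as the bent cyclodecenynone 19, whose free tertiary C10 hydroxyl then adds across the ring to the ynone β-carbon C3 (transannular 5-endo-dig oxa-Michael addition under Et3N and copper π-activation) to close the 3(2H)-furanone and the 11-oxabicyclo[6.2.1]undecane core. The closest known reaction types are the intermolecular Pd/Cu-catalysed ketone synthesis from thiol esters and terminal alkynes (an acyl Sonogashira-type coupling) and the base- or coinage-metal-mediated cyclisation of α′-hydroxy ynones to 3(2H)-furanones; what is new is their use as one medium-ring-forming cascade. Ring closures: the carbocycle by ring-closing C(sp)–C(acyl) cross-coupling, the furanone by heteroatom conjugate addition that is driven by release of the alkyne bending strain and should therefore be fast and irreversible. No stereocentre is created; C5, C6, C7, C8 and C10 pass through unchanged because the conditions are weakly basic and C10 is quaternary. The step needs cyclisation to win over oligomerisation and oxidative alkyne dimerisation and needs carbon rather than oxygen acylation: the cis-disposed arms on the butyrolactone and the gem-disubstituted C10 turn the two termini toward each other, slow addition at high dilution under argon suppresses bimolecular paths, the C5 hydroxyl could reach C1 only through an eight-membered lactone, and stoichiometric CuI holds the released ethanethiolate as CuSEt so that it cannot add to the α-methylene lactone or to the product dienone.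

## Compound list

1 | (3aR,6aR)-2,2-dimethyldihydrofuro[3,4-d][1,3]dioxol-4(3aH)-one (2,3-O-isopropylidene-D-erythronolactone) | O=C1OC[C@H]2OC(C)(C)O[C@@H]12 | starting material
2 | ethynyl(trimethyl)silane | C#C[Si](C)(C)C | starting material
3 | (3aR,6aR)-2,2-dimethyl-4-[(trimethylsilyl)ethynyl]tetrahydrofuro[3,4-d][1,3]dioxol-4-ol (mixture of anomers) | C[Si](C)(C)C#CC1(O)OC[C@H]2OC(C)(C)O[C@@H]12 | intermediate
4 | {(4R,5S)-2,2-dimethyl-5-[4-(trimethylsilyl)but-1-en-3-yn-2-yl]-1,3-dioxolan-4-yl}methanol (formed and consumed in step 2) | OC[C@H]1OC(C)(C)O[C@H]1C(=C)C#C[Si](C)(C)C | intermediate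
5 | [(4R,5S)-5-(but-1-en-3-yn-2-yl)-2,2-dimethyl-1,3-dioxolan-4-yl]methanol | OC[C@H]1OC(C)(C)O[C@H]1C(=C)C#C | intermediate
6 | (4S,5S)-5-(but-1-en-3-yn-2-yl)-2,2-dimethyl-1,3-dioxolane-4-carbaldehyde | O=C[C@H]1OC(C)(C)O[C@H]1C(=C)C#C | intermediate
7 | methyl prop-2-enoate | C=CC(=O)OC | starting material
8 | methyl 2-{[(4R,5S)-5-(but-1-en-3-yn-2-yl)-2,2-dimethyl-1,3-dioxolan-4-yl](hydroxy)methyl}prop-2-enoate (carbinol epimers) | C=C(C(=O)OC)C(O)[C@H]1OC(C)(C)O[C@H]1C(=C)C#C | intermediate
9 | methyl (2Z)-2-(bromomethyl)-3-[(4R,5S)-5-(but-1-en-3-yn-2-yl)-2,2-dimethyl-1,3-dioxolan-4-yl]prop-2-enoate | BrC/C(C(=O)OC)=C\[C@H]1OC(C)(C)O[C@H]1C(=C)C#C | intermediate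
10 | (2S,5S)-2-tert-butyl-5-methyl-1,3-dioxolan-4-one | C[C@@H]1O[C@H](C(C)(C)C)OC1=O | starting material
11 | 3-bromoprop-1-ene | C=CCBr | starting material
12 | (2S,5R)-2-tert-butyl-5-methyl-5-(prop-2-en-1-yl)-1,3-dioxolan-4-one | C=CC[C@@]1(C)O[C@H](C(C)(C)C)OC1=O | intermediate
13 | S-ethyl (2R)-2-hydroxy-2-methylpent-4-enethioate | C=CC[C@@](C(=O)SCC)(C)O | intermediate
14 | S-ethyl (2R)-2-hydroxy-2-methyl-4-oxobutanethioate | O=CC[C@@](C(=O)SCC)(C)O | intermediate
15 | methyl (3R,4R,6R)-3-[(4R,5S)-5-(but-1-en-3-yn-2-yl)-2,2-dimethyl-1,3-dioxolan-4-yl]-7-(ethylsulfanyl)-4,6-dihydroxy-6-methyl-2-methylidene-7-oxoheptanoate | C=C(C(=O)OC)[C@@H]([C@H]1OC(C)(C)O[C@H]1C(=C)C#C)[C@H](O)C[C@@](C(=O)SCC)(C)O | intermediate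
16 | methyl (3R,4R,6R)-3-[(4R,5S)-5-(but-1-en-3-yn-2-yl)-2,2-dimethyl-1,3-dioxolan-4-yl]-7-(ethylsulfanyl)-6-hydroxy-6-methyl-2-methylidene-4-[(2-methylpropanoyl)oxy]-7-oxoheptanoate | C=C(C(=O)OC)[C@@H]([C@H]1OC(C)(C)O[C@H]1C(=C)C#C)[C@H](OC(=O)C(C)C)C[C@@](C(=O)SCC)(C)O | intermediate
17 | methyl (3S,4R,6R)-3-[(1R,2S)-1,2-dihydroxy-3-methylidenepent-4-yn-1-yl]-7-(ethylsulfanyl)-6-hydroxy-6-methyl-2-methylidene-4-[(2-methylpropanoyl)oxy]-7-oxoheptanoate (formed and consumed in step 11) | C=C(C(=O)OC)[C@@H]([C@@H](O)[C@@H](O)C(=C)C#C)[C@H](OC(=O)C(C)C)C[C@@](C(=O)SCC)(C)O | intermediate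
18 | S-ethyl (2R,4R)-2-hydroxy-4-{(2R,3R)-2-[(1S)-1-hydroxy-2-methylidenebut-3-yn-1-yl]-4-methylidene-5-oxooxolan-3-yl}-2-methyl-4-[(2-methylpropanoyl)oxy]butanethioate | C=C1C(=O)O[C@@H]([C@@H](O)C(=C)C#C)[C@H]1[C@H](OC(=O)C(C)C)C[C@@](C(=O)SCC)(C)O | intermediate
19 | (5S,6R,7R,8R,10R)-5,10-dihydroxy-8-(2-methylpropanoyloxy)-1-oxogermacra-4(15),11(13)-dien-2-yn-12,6-olide, the ten-membered α′-hydroxy enynone (formed and consumed in step 12) | C=C1C(=O)O[C@@H]2[C@H]1[C@H](OC(=O)C(C)C)C[C@@](C(=O)C#CC(=C)[C@@H]2O)(C)O | intermediate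
20 | (5S,6R,7R,8R,10R)-5-hydroxy-8-(2-methylpropanoyloxy)-1-oxo-3,10-epoxygermacra-2,4(15),11(13)-trien-12,6-olide (CNP0384113.1) | C=C1C(=O)O[C@@H]2[C@H]1[C@H](OC(=O)C(C)C)C[C@@]1(C)OC(=CC1=O)C(=C)[C@@H]2O | target

## Step count and risks

Total steps: 12. Longest linear sequence: 9 (steps 1–5 and 9–12, from 1); the branch from 10 runs through steps 6–8.

**Step 12 (proposed method).** What may go wrong: bimolecular coupling to oligomers and oxidative dimerisation of the alkyne outrun the medium-ring closure, or reductive elimination to the strained ynone is too slow and the acylpalladium species decomposes. The fallback uses only known reaction types, makes the furanone first and closes the ring elsewhere; it sets out from 8 and 13 and comes back to the route at 20. Intermolecular Pd/Cu-catalysed coupling of thioester 13 with the terminal alkyne of 8 (same catalyst system, then Et2NH in EtOH to complete the 5-endo-dig closure) should give the allyl furanone F1. Lemieux–Johnson cleavage (OsO4 cat., NaIO4, 2,6-lutidine) of its isolated, most electron-rich alkene gives the furanone aldehyde F2. NBS/Me2S converts the allylic alcohol into the (Z)-allylic bromide F3. An intramolecular indium Barbier allylation at high dilution forms C7–C8 and the ten-membered ring as the macrocyclic alcohol F4. Acylation with i-PrCOCl gives the macrocyclic isobutyrate F5, and CF3CO2H/H2O removes the acetonide and closes the lactone to give 20.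

**Step 9.** What may go wrong: poor discrimination between the two faces of the allylindium species, so that the syn adduct epimeric at both C7 and C8 forms beside 15; or acyl transfer from sulfur to the new C8 hydroxyl before it is acylated. The fallback replaces the metal-in-water Barbier step by a preformed, geometrically defined allylboronate that reacts through a tight closed transition state and can be steered by a chiral acid; it sets out from 8 (with 14 as partner) and comes back at 15. Acetylation of 8 (Ac2O, pyridine) gives the acetate F6. Pd2(dba)3-catalysed borylation with B2pin2 gives the rearranged primary allylboronate F7, with the dioxolanyl group cis to CH2B. Allylboration of 14 catalysed by Sc(OTf)3 or, if the aldehyde face must be set by the catalyst, by a chiral BINOL-derived phosphoric acid, followed by aqueous work-up, gives 15.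

**Step 2.** What may go wrong: slow opening of the hemiketal, epimerisation at C5 by the basic ylide in the open hydroxy ynone (cis-dioxolane to trans), or conjugate addition of the ylide. The fallback uses an open-chain ketone and a non-basic methylenation; it sets out from 1 and comes back at 5. Aminolysis of 1 (MeNHOMe·HCl, AlMe3) gives the hydroxy Weinreb amide F8, silylation (TBSCl, imidazole) gives the silyl ether amide F9, and LiC≡CSiMe3 gives the silylated ynone F10. Takai–Lombardo methylenation (Zn, CH2Br2, TiCl4) gives the bis-silylated enyne F11, and Bu4NF removes both silyl groups to give 5.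

## Further compounds

F1 | step 12 | allyl furanone: methyl 2-{hydroxy[(4R,5S)-2,2-dimethyl-5-{1-[(5R)-5-methyl-4-oxo-5-(prop-2-en-1-yl)-4,5-dihydrofuran-2-yl]ethenyl}-1,3-dioxolan-4-yl]methyl}prop-2-enoate (carbinol epimers) | C=CC[C@@]1(C)OC(=CC1=O)C(=C)[C@@H]2OC(C)(C)O[C@@H]2C(O)C(=C)C(=O)OC
F2 | step 12 | furanone aldehyde: the 2-oxoethyl analogue of F1 (allyl group cleaved to CH2CHO) | O=CC[C@@]1(C)OC(=CC1=O)C(=C)[C@@H]2OC(C)(C)O[C@@H]2C(O)C(=C)C(=O)OC
F3 | step 12 | (Z)-allylic bromide: methyl (2Z)-2-(bromomethyl)-3-[(4R,5S)-2,2-dimethyl-5-{1-[(5R)-5-methyl-4-oxo-5-(2-oxoethyl)-4,5-dihydrofuran-2-yl]ethenyl}-1,3-dioxolan-4-yl]prop-2-enoate | O=CC[C@@]1(C)OC(=CC1=O)C(=C)[C@@H]2OC(C)(C)O[C@@H]2/C=C(\CBr)C(=O)OC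
F4 | step 12 | macrocyclic alcohol: ten-membered furanone carbocycle closed at C7–C8, free C8 hydroxyl, 5,6-O-isopropylidene, methyl acrylate unit on C7 (configuration as in 20) | C=C(C(=O)OC)[C@@H]1[C@H](O)C[C@@]2(C)OC(=CC2=O)C(=C)[C@@H]3OC(C)(C)O[C@H]13
F5 | step 12 | macrocyclic isobutyrate: 8-O-(2-methylpropanoyl) derivative of F4 | C=C(C(=O)OC)[C@@H]1[C@H](OC(=O)C(C)C)C[C@@]2(C)OC(=CC2=O)C(=C)[C@@H]3OC(C)(C)O[C@H]13
F6 | step 9 | acetate of 8 (O-acetyl derivative, dioxolane configuration unchanged) | C=C(C(=O)OC)C(OC(C)=O)[C@H]1OC(C)(C)O[C@H]1C(=C)C#C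
F7 | step 9 | pinacol allylboronate corresponding to 9 (CH2Bpin in place of CH2Br, dioxolanyl group cis to CH2B) | CC1(C)OB(C/C(C(=O)OC)=C\[C@H]2OC(C)(C)O[C@H]2C(=C)C#C)OC1(C)C
F8 | step 2 | (4R,5R)-5-(hydroxymethyl)-N-methoxy-N,2,2-trimethyl-1,3-dioxolane-4-carboxamide | OC[C@H]1OC(C)(C)O[C@H]1C(=O)N(C)OC
F9 | step 2 | (4R,5R)-5-{[tert-butyl(dimethyl)silyl]oxymethyl}-N-methoxy-N,2,2-trimethyl-1,3-dioxolane-4-carboxamide | CC(C)(C)[Si](C)(C)OC[C@H]1OC(C)(C)O[C@H]1C(=O)N(C)OC
F10 | step 2 | 1-[(4R,5R)-5-{[tert-butyl(dimethyl)silyl]oxymethyl}-2,2-dimethyl-1,3-dioxolan-4-yl]-3-(trimethylsilyl)prop-2-yn-1-one | CC(C)(C)[Si](C)(C)OC[C@H]1OC(C)(C)O[C@H]1C(=O)C#C[Si](C)(C)C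
F11 | step 2 | tert-butyl{[(4R,5S)-2,2-dimethyl-5-[4-(trimethylsilyl)but-1-en-3-yn-2-yl]-1,3-dioxolan-4-yl]methoxy}dimethylsilane | CC(C)(C)[Si](C)(C)OC[C@H]1OC(C)(C)O[C@H]1C(=C)C#C[Si](C)(C)C
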